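**Retrosynthetic overview**
1. Target 13 ⇐ hepta-O-methyl ether 12 by global demethylation.
2. Second ring (δ-type dihydrobenzofuran on the stilbene phenol ring; C3–C4′, C2–C3 and C2–O bonds) ⇐ aryl-metal from bromide 8 + O-Boc salicylaldehyde 11 + chiral sulfonium benzylide from 3, through a dearomatised o-quinone methide (o-QM) and [4+1] annulation.
3. First ring (ε-type dihydrobenzofuran on the central resorcinol ring) of 8 ⇐ the same three-component o-QM/[4+1] from O-Boc salicylaldehyde 6 + 3,5-dimethoxyphenyl Grignard + the same ylide.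
4. 6 ⇐ 2-bromo-4,6-dimethoxybenzaldehyde; 11 ⇐ pterostilbene; 3 ⇐ isothiocineole + anisyl alcohol.
5. Both rings are homochiral (2S,3S), so one enantiomer of one chiral ylide is meant to set all four stereocentres.

Assumption: the SMILES is read as the all-(S), trans,trans isomer (2S,3S in each dihydrobenzofuran).
Assumption: isothiocineole and 2-bromo-4,6-dimethoxybenzaldehyde are taken as purchasable; the (1R,4R,5R) sulfide is drawn and assumed to be the enantiomer that gives (R,R)-stilbene oxide in the benchmark benzaldehyde epoxidation, which corresponds to 2S here (the CIP priorities at the ylide carbon swap between epoxide and dihydrobenzofuran). If a model run shows the opposite sense, the (1S,4S,5S) sulfide is used with no other change.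

**Step 1**
Reactants: 1 (1R,4R,5R)-isothiocineole; 2 4-methoxybenzyl alcohol
Product: 3 (1R,4R,5R)-6-(4-methoxybenzyl)-4,7,7-trimethyl-6-thiabicyclo[3.2.1]octan-6-ium tetrafluoroborate (single diastereomer at sulfur expected; S descriptor not encoded)
Conditions: HBF4·OEt2, CH2Cl2, 0 °C → rt; precipitate with Et2O
Reagents that add atoms: tetrafluoroboric acid (counter-ion), [H+].F[B-](F)(F)F
Why: SN1 S-alkylation of the sulfide by the 4-methoxybenzyl cation (sulfonium salt formation); no carbon stereocentre is created.

**Step 2**
Reactants: 4 2-bromo-4,6-dimethoxybenzaldehyde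
Product: 5 2-bromo-6-hydroxy-4-methoxybenzaldehyde
Conditions: BCl3 (1.2 equiv), CH2Cl2, −78 → 0 °C; aq. workup
Reagents that add atoms: none
Why: Chelation-controlled Lewis-acid demethylation; BCl3 bridges the aldehyde oxygen and the ortho methoxy group, so only that ether is cleaved and the para OMe and the bromide are untouched.

**Step 3**
Reactants: 5
Product: 6 tert-butyl (3-bromo-2-formyl-5-methoxyphenyl) carbonate
Conditions: Boc2O, i-Pr2NEt, DMAP (cat.), CH2Cl2, 0 °C → rt
Reagents that add atoms: di-tert-butyl dicarbonate, CC(C)(C)OC(=O)OC(=O)OC(C)(C)C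
Why: DMAP-catalysed O-acylation of the phenol; the carbonate is the latent leaving group for the o-QM generation in Step 4.

**Step 4**
Reactants: 6; 7 1-bromo-3,5-dimethoxybenzene (as its Grignard reagent); 3 (as its ylide)
Product: 8 (2S,3S)-4-bromo-3-(3,5-dimethoxyphenyl)-6-methoxy-2-(4-methoxyphenyl)-2,3-dihydro-1-benzofuran (trans)
Conditions: 7, Mg, THF; add to 6, THF, −78 °C; then ylide [3, LiHMDS, THF, −78 °C] by cannula, −78 °C → rt; chromatography (removes cis isomer, recovers 1), recrystallise
Reagents that add atoms: none beyond the listed reactants (aryl from 3,5-dimethoxyphenylmagnesium bromide, COc1cc([Mg]Br)cc(OC)c1; ArCH unit from 3)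
Why: Proposed new method: the Grignard adds to the aldehyde, the magnesium alkoxide takes over the Boc group and the freed phenoxide expels tert-butyl carbonate to give the dearomatised β-aryl o-quinone methide (known anionic o-QM generation from O-Boc salicylaldehydes), which is trapped by the semi-stabilised chiral benzylide through Michael addition and 5-exo-tet O-alkylation (closest known reactions: o-QM + sulfur ylide [4+1] annulation to trans-2,3-dihydrobenzofurans, and asymmetric sulfur-ylide epoxidation/cyclopropanation); the sulfide blocks one face of the ylide carbon, which fixes C2 after SN2 inversion, and anti approach to the o-QM places the two aryl groups trans, fixing C3.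

**Step 5**
Reactants: 9 pterostilbene
Product: 10 5-[(E)-2-(3,5-dimethoxyphenyl)ethenyl]-2-hydroxybenzaldehyde
Conditions: MgCl2, Et3N, (CH2O)n, MeCN, reflux
Reagents that add atoms: paraformaldehyde (formaldehyde), C=O
Why: Magnesium-phenoxide-directed ortho-formylation (Casnati–Skattebøl); the para position is blocked, both ortho positions are equivalent, and the stilbene is inert to these conditions.

**Step 6**
Reactants: 10
Product: 11 tert-butyl {4-[(E)-2-(3,5-dimethoxyphenyl)ethenyl]-2-formylphenyl} carbonate
Conditions: Boc2O, i-Pr2NEt, DMAP (cat.), CH2Cl2, 0 °C → rt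
Reagents that add atoms: di-tert-butyl dicarbonate, CC(C)(C)OC(=O)OC(=O)OC(C)(C)C
Why: DMAP-catalysed O-acylation of the phenol, as in Step 3.

**Step 7**
Reactants: 8 (as its aryl-magnesium); 11; 3 (as its ylide, same enantiomer as in Step 4)
Product: 12 hepta-O-methyl-trans-diptoindonesin B, i.e. (2S,3S)-4-[(2S,3S)-5-[(E)-2-(3,5-dimethoxyphenyl)ethenyl]-2-(4-methoxyphenyl)-2,3-dihydro-1-benzofuran-3-yl]-3-(3,5-dimethoxyphenyl)-6-methoxy-2-(4-methoxyphenyl)-2,3-dihydro-1-benzofuran
Conditions: 8, t-BuLi (2 equiv), THF, −78 °C; MgBr2·OEt2; then 11, −78 °C; then ylide [3, LiHMDS, THF, −78 °C], −78 °C → rt; chromatography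
Reagents that add atoms: none beyond the listed reactants
Why: Proposed new method: Br/Li exchange and transmetalation give the aryl-magnesium, which adds to 11 and triggers the same Boc-transfer/elimination to a stilbene-substituted o-quinone methide, trapped by the chiral ylide in a [4+1] annulation (same precedents as Step 4); the ylide face sets C2 (S) and anti addition sets C3 (S) trans to it, and because the existing ring makes any mis-set centre a diastereomer, it is separable.

**Step 8**
Reactants: 12
Product: 13 trans-diptoindonesin B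
Conditions: BBr3 (excess), CH2Cl2, −78 °C → rt; MeOH then H2O quench
Reagents that add atoms: none
Why: Lewis-acid cleavage of the seven aryl methyl ethers (BBr3 demethylation); if a benzylic C2–O bond opens transiently it should reclose through the p-quinone methide to the thermodynamically preferred trans ring, and C3/C3′ and the E-alkene are not ionisable under these conditions.

**Compound list**
1 | (1R,4R,5R)-isothiocineole | C[C@@H]1CC[C@@H]2C[C@H]1SC2(C)C | starting material
2 | 4-methoxybenzyl alcohol | COc1ccc(CO)cc1 | starting material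
3 | (1R,4R,5R)-6-(4-methoxybenzyl)-4,7,7-trimethyl-6-thiabicyclo[3.2.1]octan-6-ium tetrafluoroborate | C[C@@H]1CC[C@@H]2C[C@H]1[S+](Cc1ccc(OC)cc1)C2(C)C.F[B-](F)(F)F | intermediate (chiral reagent)
4 | 2-bromo-4,6-dimethoxybenzaldehyde | COc1cc(Br)c(C=O)c(OC)c1 | starting material
5 | 2-bromo-6-hydroxy-4-methoxybenzaldehyde | COc1cc(O)c(C=O)c(Br)c1 | intermediate
6 | tert-butyl (3-bromo-2-formyl-5-methoxyphenyl) carbonate | COc1cc(OC(=O)OC(C)(C)C)c(C=O)c(Br)c1 | intermediate
7 | 1-bromo-3,5-dimethoxybenzene | COc1cc(Br)cc(OC)c1 | starting material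
8 | (2S,3S)-4-bromo-3-(3,5-dimethoxyphenyl)-6-methoxy-2-(4-methoxyphenyl)-2,3-dihydro-1-benzofuran | Brc1cc(OC)cc2c1[C@H](c1cc(OC)cc(OC)c1)[C@@H](c1ccc(OC)cc1)O2 | intermediate
9 | pterostilbene | COc1cc(/C=C/c2ccc(O)cc2)cc(OC)c1 | starting material
10 | 5-[(E)-2-(3,5-dimethoxyphenyl)ethenyl]-2-hydroxybenzaldehyde | COc1cc(/C=C/c2ccc(O)c(C=O)c2)cc(OC)c1 | intermediate
11 | tert-butyl {4-[(E)-2-(3,5-dimethoxyphenyl)ethenyl]-2-formylphenyl} carbonate | COc1cc(/C=C/c2ccc(OC(=O)OC(C)(C)C)c(C=O)c2)cc(OC)c1 | intermediate
12 | hepta-O-methyl-trans-diptoindonesin B (2S,3S,2′S,3′S) | COc1ccc([C@H]2Oc3ccc(/C=C/c4cc(OC)cc(OC)c4)cc3[C@@H]2c2cc(OC)cc3c2[C@H](c2cc(OC)cc(OC)c2)[C@@H](c2ccc(OC)cc2)O3)cc1 | intermediate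
13 | trans-diptoindonesin B | Oc1ccc([C@H]2Oc3ccc(/C=C/c4cc(O)cc(O)c4)cc3[C@@H]2c2cc(O)cc3c2[C@H](c2cc(O)cc(O)c2)[C@@H](c2ccc(O)cc2)O3)cc1 | target

**Totals**
Total steps: 8. Longest linear sequence: 5 (4 → 5 → 6 → 8 → 12 → 13).

**Steps most likely to fail**
1. Step 4 – the ylide may not trap the o-QM cleanly, and ee or trans:cis may be low (the 4-methoxybenzyl sulfonium could close by an SN1 path). Fallback: build this ring by Rh(II)-catalysed enantioselective C–H insertion of a diaryl carbene instead. From 5: PMB ether, ArMgBr addition and oxidation to the benzophenone, hydrazone, MnO2, chiral Rh2(PTAD)4 to the cis ring, then acid epimerisation at C2 to trans.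
2. Step 7 – the hindered aryl-magnesium may add poorly, and the existing ring may be mismatched with the ylide. Fallback: reverse the polarity and go stepwise. Formylate 8 (t-BuLi, DMF), ortho-hydroxyalkylate the bromomagnesium phenoxide of pterostilbene with that aldehyde, convert the benzhydrol to its aryl sulfone, and run a base-mediated o-QM/[4+1] on the isolated precursor.
3. Step 8 – sevenfold demethylation in the presence of two acid-labile 2-aryl dihydrobenzofurans and an electron-rich stilbene. Fallback: rebuild the route on phenol protection that comes off without BBr3 (cyclopropylmethyl or TBS ethers carried from 3,5-dihydroxy building blocks and resveratrol), finishing with HCl/EtOH or TBAF.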